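**Retrosynthetic overview**

1. The route rests on ring A. Its four contiguous carbons C(Br)–C(Et)–C(Br)–C(H) are C3–C6 of 3,5‑dibromo‑4‑ethyl‑2‑pyrone 26. Its other two carbons are the ring‑fusion carbons of ring B (one bonded to the lactone‑bearing CH, one to CMe2) and come from the C=C of silyl enol ether 20. Ring A is closed last by Diels–Alder addition, then loss of CO2 and Me3SiOH.
2. Caged ketone 19 (ring B, seven‑membered ring, γ‑lactone) comes from monocyclic keto ester aldehyde 17 in one base‑mediated operation: aldol bond from the ketone α‑carbon to the aldehyde carbon, then lactonisation. The quaternary carbon dictates the other three stereocentres.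
3. 17 comes from dimedone: vinylogous ester, α′‑alkylation with ketal iodide 6, Pd‑catalysed asymmetric decarboxylative allylation (quaternary stereocentre; the allyl group is then cut down to the methyl group), and carbonyl transposition with introduction of the ester carbon by enol triflate carbonylation.
4. Ring order: ring B (dimedone) → seven‑membered ring and lactone (step 14) → ring A (step 20); then ketal removal and Saegusa dehydrogenation to the enone.
5. Pyrone 26 comes from ethyl 3‑oxopentanoate: (Z)‑enol triflate, Suzuki coupling with an ethoxyvinyl boronate, acid cyclisation, dibromination.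

Key step: step 20

Assumption (remark on the chemistry): in step 7 the (S)‑phosphinooxazoline ligand is taken to give the (R)‑quaternary centre, by analogy with its known sense of induction for cyclic ketone enolates; if the sense proves opposite, the (R)‑ligand is used.

**Route**

Step 1
Reactants: 1 dimedone
Product: 2 3‑isobutoxy‑5,5‑dimethylcyclohex‑2‑en‑1‑one
Conditions: i‑BuOH, TsOH (cat.), PhMe, reflux, Dean–Stark
Reagents that add atoms: isobutanol, CC(C)CO
Why: Acid‑catalysed condensation of the enolised 1,3‑dione with the alcohol (vinylogous ester formation), driven by removal of water; no stereocentre is formed.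

Step 2
Reactants: 3 ethyl 4‑(benzyloxy)‑3‑oxobutanoate
Product: 4 ethyl 2‑{2‑[(benzyloxy)methyl]‑1,3‑dioxolan‑2‑yl}acetate
Conditions: HOCH2CH2OH, TsOH (cat.), PhMe, reflux, Dean–Stark
Reagents that add atoms: ethylene glycol, OCCO
Why: Standard ketalisation of the ketone of a β‑keto ester, so that the ketone protection is in place before the chain meets ring B.

Step 3
Reactants: 4 ethyl 2‑{2‑[(benzyloxy)methyl]‑1,3‑dioxolan‑2‑yl}acetate
Product: 5 2‑{2‑[(benzyloxy)methyl]‑1,3‑dioxolan‑2‑yl}ethan‑1‑ol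
Conditions: LiAlH4, THF, 0 °C
Reagents that add atoms: none
Why: Hydride reduction of the ester to the primary alcohol; the dioxolane and the benzyl ether are inert to LiAlH4.

Step 4
Reactants: 5 2‑{2‑[(benzyloxy)methyl]‑1,3‑dioxolan‑2‑yl}ethan‑1‑ol
Product: 6 2‑[(benzyloxy)methyl]‑2‑(2‑iodoethyl)‑1,3‑dioxolane
Conditions: I2, PPh3, imidazole, CH2Cl2, 0 °C → rt
Reagents that add atoms: iodine, II
Why: Appel‑type iodination: SN2 displacement of the oxyphosphonium ion by iodide under non‑acidic conditions that spare the ketal.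

Step 5
Reactants: 2 3‑isobutoxy‑5,5‑dimethylcyclohex‑2‑en‑1‑one; 6 2‑[(benzyloxy)methyl]‑2‑(2‑iodoethyl)‑1,3‑dioxolane
Product: 7 rac‑6‑(2‑{2‑[(benzyloxy)methyl]‑1,3‑dioxolan‑2‑yl}ethyl)‑3‑isobutoxy‑5,5‑dimethylcyclohex‑2‑en‑1‑one
Conditions: LiN(i‑Pr)2, THF, −78 °C; then 6, HMPA, −78 → 0 °C
Reagents that add atoms: none
Why: Kinetic α′‑deprotonation of the vinylogous ester and SN2 alkylation of the lithium enolate with the unbranched primary iodide (enolate alkylation); the new tertiary centre is racemic and is erased as an enolate in step 6.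

Step 6
Reactants: 7 rac‑6‑(2‑{2‑[(benzyloxy)methyl]‑1,3‑dioxolan‑2‑yl}ethyl)‑3‑isobutoxy‑5,5‑dimethylcyclohex‑2‑en‑1‑one; 8 allyl chloroformate
Product: 9 allyl [2‑(2‑{2‑[(benzyloxy)methyl]‑1,3‑dioxolan‑2‑yl}ethyl)‑5‑isobutoxy‑3,3‑dimethylcyclohexa‑1,5‑dien‑1‑yl] carbonate
Conditions: LiN(i‑Pr)2, TMEDA, THF, −78 °C; then 8
Reagents that add atoms: none
Why: The hindered, fully substituted lithium enolate is acylated on oxygen by the chloroformate (enolate O‑acylation), giving the allyl enol carbonate needed for the decarboxylative allylation.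

Step 7
Reactants: 9 allyl [2‑(2‑{2‑[(benzyloxy)methyl]‑1,3‑dioxolan‑2‑yl}ethyl)‑5‑isobutoxy‑3,3‑dimethylcyclohexa‑1,5‑dien‑1‑yl] carbonate
Product: 10 (R)‑6‑allyl‑6‑(2‑{2‑[(benzyloxy)methyl]‑1,3‑dioxolan‑2‑yl}ethyl)‑3‑isobutoxy‑5,5‑dimethylcyclohex‑2‑en‑1‑one
Conditions: Pd2(dba)3 (2.5 mol%), (S)‑(CF3)3‑t‑BuPHOX (electron‑poor phosphinooxazoline, 6 mol%), PhMe, 30 °C
Reagents that add atoms: none
Why: Pd‑catalysed decarboxylative asymmetric allylic alkylation (Tsuji allylation): zerovalent palladium ionises the allyl carbonate, CO2 is lost, and the allylpalladium enolate pair bound to the chiral ligand recombines at the α′‑carbon on one enolate face, which sets the quaternary stereocentre next to CMe2.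

Step 8
Reactants: 10 (R)‑6‑allyl‑6‑(2‑{2‑[(benzyloxy)methyl]‑1,3‑dioxolan‑2‑yl}ethyl)‑3‑isobutoxy‑5,5‑dimethylcyclohex‑2‑en‑1‑one
Product: 11 2‑[(R)‑1‑(2‑{2‑[(benzyloxy)methyl]‑1,3‑dioxolan‑2‑yl}ethyl)‑4‑isobutoxy‑6,6‑dimethyl‑2‑oxocyclohex‑3‑en‑1‑yl]acetaldehyde
Conditions: OsO4 (cat.), NaIO4, 2,6‑lutidine, dioxane/H2O, rt
Reagents that add atoms: osmium tetroxide, O=[Os](=O)(=O)=O (catalytic oxygen carrier); sodium periodate, [Na+].[O-]I(=O)(=O)=O (terminal oxygen source)
Why: Lemieux–Johnson oxidation: OsO4 dihydroxylates the terminal alkene much faster than the push–pull enone C=C and periodate cleaves the diol to the aldehyde; the stereocentre is untouched.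

Step 9
Reactants: 11 2‑[(R)‑1‑(2‑{2‑[(benzyloxy)methyl]‑1,3‑dioxolan‑2‑yl}ethyl)‑4‑isobutoxy‑6,6‑dimethyl‑2‑oxocyclohex‑3‑en‑1‑yl]acetaldehyde
Product: 12 (S)‑6‑(2‑{2‑[(benzyloxy)methyl]‑1,3‑dioxolan‑2‑yl}ethyl)‑3‑isobutoxy‑5,5,6‑trimethylcyclohex‑2‑en‑1‑one
Conditions: RhCl3·3H2O (5 mol%), dppp (10 mol%), diglyme, 160 °C
Reagents that add atoms: none
Why: Rhodium‑catalysed decarbonylation of the unhindered primary aldehyde (Tsuji–Wilkinson reaction) turns the CH2–CHO arm into the methyl group of the quaternary carbon with retention of that centre (the descriptor changes only through the priority rules).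

Step 10
Reactants: 12 (S)‑6‑(2‑{2‑[(benzyloxy)methyl]‑1,3‑dioxolan‑2‑yl}ethyl)‑3‑isobutoxy‑5,5,6‑trimethylcyclohex‑2‑en‑1‑one
Product: 13 (S)‑6‑(2‑{2‑[(benzyloxy)methyl]‑1,3‑dioxolan‑2‑yl}ethyl)‑3‑isobutoxy‑5,5,6‑trimethylcyclohexa‑1,3‑dien‑1‑yl trifluoromethanesulfonate
Conditions: LiN(i‑Pr)2, THF, −78 °C; then N‑(5‑chloro‑2‑pyridyl)triflimide, −78 → 0 °C
Reagents that add atoms: N‑(5‑chloro‑2‑pyridyl)bis(trifluoromethanesulfonimide), O=S(=O)(N(c1ccc(Cl)cn1)S(=O)(=O)C(F)(F)F)C(F)(F)F
Why: With the α′‑position quaternary, the base can only remove a γ‑proton, and the extended dienolate is sulfonylated on oxygen (enolate O‑triflation), which marks the former carbonyl carbon as the future ester‑bearing carbon.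

Step 11
Reactants: 13 (S)‑6‑(2‑{2‑[(benzyloxy)methyl]‑1,3‑dioxolan‑2‑yl}ethyl)‑3‑isobutoxy‑5,5,6‑trimethylcyclohexa‑1,3‑dien‑1‑yl trifluoromethanesulfonate
Product: 15 methyl (S)‑6‑(2‑{2‑[(benzyloxy)methyl]‑1,3‑dioxolan‑2‑yl}ethyl)‑5,5,6‑trimethyl‑3‑oxocyclohex‑1‑ene‑1‑carboxylate, via dienyl methyl ester 14 (not isolated)
Conditions: Pd(OAc)2 (5 mol%), dppp, CO (1 atm), MeOH, Et3N, DMF, 60 °C; then 1 M HCl, THF, 0 °C
Reagents that add atoms: carbon monoxide, [C-]#[O+]; methanol, CO; water, O
Why: Pd‑catalysed alkoxycarbonylation of the enol triflate (oxidative addition, CO insertion, methanolysis) installs the ester carbon, and cold dilute acid hydrolyses the far more labile enol ether rather than the inductively deactivated dioxolane, which completes the 1,3‑carbonyl transposition.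

Step 12
Reactants: 15 methyl (S)‑6‑(2‑{2‑[(benzyloxy)methyl]‑1,3‑dioxolan‑2‑yl}ethyl)‑5,5,6‑trimethyl‑3‑oxocyclohex‑1‑ene‑1‑carboxylate
Product: 16 methyl (2R)‑2‑{2‑[2‑(hydroxymethyl)‑1,3‑dioxolan‑2‑yl]ethyl}‑2,3,3‑trimethyl‑5‑oxocyclohexane‑1‑carboxylate (both C‑1 epimers)
Conditions: H2 (1 atm), 10% Pd/C, EtOAc, rt
Reagents that add atoms: none
Why: Heterogeneous hydrogenation saturates the electron‑poor trisubstituted alkene and hydrogenolyses the benzyl ether in one operation; the ester‑bearing centre is formed without control but is equilibrated in step 14.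

Step 13
Reactants: 16 methyl (2R)‑2‑{2‑[2‑(hydroxymethyl)‑1,3‑dioxolan‑2‑yl]ethyl}‑2,3,3‑trimethyl‑5‑oxocyclohexane‑1‑carboxylate
Product: 17 methyl (2R)‑2‑[2‑(2‑formyl‑1,3‑dioxolan‑2‑yl)ethyl]‑2,3,3‑trimethyl‑5‑oxocyclohexane‑1‑carboxylate (both C‑1 epimers)
Conditions: Dess–Martin periodinane, CH2Cl2, rt
Reagents that add atoms: none
Why: Dess–Martin oxidation of the primary alcohol gives the non‑enolisable α‑ketal aldehyde under near‑neutral conditions without touching ketone, ester or ketal.

Step 14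
Reactants: 17 methyl (2R)‑2‑[2‑(2‑formyl‑1,3‑dioxolan‑2‑yl)ethyl]‑2,3,3‑trimethyl‑5‑oxocyclohexane‑1‑carboxylate
Product: 19 caged keto lactone ketal (bicyclo[4.3.1]decan‑9‑one core; 6,7,7‑trimethyl; 3,3‑ethylenedioxy; γ‑lactone from the C‑10 carboxyl to the C‑2 oxygen), via bicyclic aldol hydroxy ester 18 (not isolated)
Conditions: NaOMe (0.3 equiv), MeOH/THF, 0 → 40 °C; then AcOH
Reagents that add atoms: none
Why: Reversible intramolecular aldol addition of the ring‑ketone enolate to the non‑enolisable aldehyde closes the seven‑membered ring, and the aldolate whose carbinol oxygen and ester (epimerised through its enolate) lie on the same face is trapped as the γ‑lactone, so thermodynamic control funnels the material into the one cage that the quaternary centre allows and thereby fixes the three new stereocentres (aldol addition–lactonisation cascade).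

Step 15
Reactants: 19 caged keto lactone ketal
Product: 20 trimethylsilyl enol ether of 19 (C=C between the former carbonyl carbon and the CH next to CMe2)
Conditions: LiN(i‑Pr)2, TMSCl (in situ), THF, −78 °C; Et3N
Reagents that add atoms: chlorotrimethylsilane, C[Si](C)(C)Cl
Why: Kinetic enolisation with in situ silylation (silyl enol ether formation) can only go toward the CH2 next to CMe2, because the other α‑hydrogen is an equatorial bridgehead hydrogen whose enolate would be a strained bridgehead alkene.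

Step 16
Reactants: 21 ethyl 3‑oxopentanoate
Product: 22 ethyl (Z)‑3‑(trifluoromethylsulfonyloxy)pent‑2‑enoate
Conditions: Tf2O, aq. LiOH, PhMe, 5 °C
Reagents that add atoms: triflic anhydride, O=S(=O)(OS(=O)(=O)C(F)(F)F)C(F)(F)F
Why: The chelated lithium (Z)‑enolate of the β‑keto ester is trapped on oxygen by Tf2O (enol triflate formation), giving the (Z)‑geometry in which triflate and ester are cis.

Step 17
Reactants: 22 ethyl (Z)‑3‑(trifluoromethylsulfonyloxy)pent‑2‑enoate; 23 (E)‑2‑(2‑ethoxyvinyl)‑4,4,5,5‑tetramethyl‑1,3,2‑dioxaborolane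
Product: 24 ethyl (2Z,4E)‑5‑ethoxy‑3‑ethylpenta‑2,4‑dienoate
Conditions: Pd(PPh3)4 (5 mol%), K3PO4, dioxane/H2O, 60 °C
Reagents that add atoms: none
Why: Suzuki–Miyaura coupling of the vinyl triflate with the alkenyl boronate goes with retention at both alkenes, placing the masked aldehyde carbon cis to the ester.

Step 18
Reactants: 24 ethyl (2Z,4E)‑5‑ethoxy‑3‑ethylpenta‑2,4‑dienoate
Product: 25 4‑ethyl‑2H‑pyran‑2‑one
Conditions: TsOH·H2O, wet PhMe, 90 °C
Reagents that add atoms: water, O
Why: Acid hydrolysis of the enol ether unveils the (Z)‑configured aldehyde ester, whose enol attacks the cis ester and closes the 2‑pyrone with loss of ethanol (enol lactonisation).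

Step 19
Reactants: 25 4‑ethyl‑2H‑pyran‑2‑one
Product: 26 3,5‑dibromo‑4‑ethyl‑2H‑pyran‑2‑one
Conditions: Br2 (2.2 equiv), CH2Cl2, 0 °C → rt; then Et3N
Reagents that add atoms: bromine, BrBr
Why: Electrophilic bromination of the 2‑pyrone (addition–elimination, HBr removed by the amine) at its two nucleophilic positions C3 and C5, both flanking the ethyl group, while C6 stays unsubstituted.

Step 20
Reactants: 20 trimethylsilyl enol ether of 19; 26 3,5‑dibromo‑4‑ethyl‑2H‑pyran‑2‑one
Product: 29 ketal‑protected dihydrosalimabromide, via bridged lactone cycloadduct 27 (not isolated), via cyclohexadiene 28 (not isolated)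
Conditions: 26 (2 equiv), 2,6‑di‑tert‑butyl‑4‑methylpyridine (0.2 equiv), PhMe, sealed tube, 140 °C
Reagents that add atoms: none
Why: Inverse‑electron‑demand Diels–Alder reaction in which the electron‑poor dibromopyrone 26 is the diene and the silyl enol ether 20 the dienophile: the nucleophilic CH carbon of 20 bonds to pyrone C6 and the silyloxy carbon to C3 in an asynchronous [4+2] addition that gives bridged lactone 27. Retro‑Diels–Alder loss of CO2 from 27 gives cyclohexadiene 28, and 1,2‑elimination of Me3SiOH aromatises it, so ring A is closed by cycloaddition across the enol ether C=C and made irreversible by the two extrusions. The closest known reaction type is the pyrone Diels–Alder/retro‑Diels–Alder benzannulation of 2‑pyrones with enol ethers and enamines. No lasting stereocentre is created, since the sp3 centres of 27 all vanish on aromatisation and the four stereocentres of 20 carry no readily enolisable hydrogen. Only regioselectivity is needed; it follows from the polarity match between the enol ether β‑carbon and the electrophilic C6 of the pyrone, and from the enol ether double bond, which can only lie toward the CH2 next to CMe2. Because the two halogens and the ethyl group are already on the pyrone, ring A needs no substitution chemistry afterwards.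

Step 21
Reactants: 29 ketal‑protected dihydrosalimabromide
Product: 30 dihydrosalimabromide (saturated seven‑ring ketone)
Conditions: TFA/H2O, CH2Cl2, rt → 40 °C
Reagents that add atoms: water, O
Why: Acid‑catalysed ketal hydrolysis; the lactone, the aryl bromides and the stereocentres are stable to aqueous acid.

Step 22
Reactants: 30 dihydrosalimabromide
Product: 31 trimethylsilyl enol ether of 30 (C=C toward the ring CH2)
Conditions: TMSOTf, Et3N, CH2Cl2, 0 °C
Reagents that add atoms: trimethylsilyl triflate, C[Si](C)(C)OS(=O)(=O)C(F)(F)F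
Why: Soft enolisation (silyl enol ether formation) can only go toward the CH2 group, since the other α‑carbon is the bridgehead carbon that bears the lactone oxygen.

Step 23
Reactants: 31 trimethylsilyl enol ether of 30
Product: 32 salimabromide
Conditions: Pd(OAc)2 (1.1 equiv), MeCN, rt
Reagents that add atoms: none
Why: Saegusa–Ito oxidation: divalent palladium gives the α‑palladated ketone and β‑hydride elimination forms the ring enone (necessarily cis in the seven‑membered ring); no stereocentre is affected and the hindered aryl bromides should not react in the absence of phosphine.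

**Compound list**

1 | dimedone (5,5‑dimethylcyclohexane‑1,3‑dione) | CC1(C)CC(=O)CC(=O)C1 | starting material
2 | 3‑isobutoxy‑5,5‑dimethylcyclohex‑2‑en‑1‑one | CC(C)COC1=CC(=O)CC(C)(C)C1 | intermediate
3 | ethyl 4‑(benzyloxy)‑3‑oxobutanoate | CCOC(=O)CC(=O)COCc1ccccc1 | starting material
4 | ethyl 2‑{2‑[(benzyloxy)methyl]‑1,3‑dioxolan‑2‑yl}acetate | CCOC(=O)CC1(COCc2ccccc2)OCCO1 | intermediate
5 | 2‑{2‑[(benzyloxy)methyl]‑1,3‑dioxolan‑2‑yl}ethan‑1‑ol | OCCC1(COCc2ccccc2)OCCO1 | intermediate
6 | 2‑[(benzyloxy)methyl]‑2‑(2‑iodoethyl)‑1,3‑dioxolane | ICCC1(COCc2ccccc2)OCCO1 | intermediate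
7 | rac‑6‑(2‑{2‑[(benzyloxy)methyl]‑1,3‑dioxolan‑2‑yl}ethyl)‑3‑isobutoxy‑5,5‑dimethylcyclohex‑2‑en‑1‑one | C1C(OCC(C)C)=CC(=O)C(CCC2(COCc3ccccc3)OCCO2)C1(C)C | intermediate
8 | allyl chloroformate | C=CCOC(Cl)=O | starting material
9 | allyl enol carbonate of 7 | C1C(OCC(C)C)=CC(OC(=O)OCC=C)=C(CCC2(COCc3ccccc3)OCCO2)C1(C)C | intermediate
10 | (R)‑6‑allyl‑6‑(2‑{2‑[(benzyloxy)methyl]‑1,3‑dioxolan‑2‑yl}ethyl)‑3‑isobutoxy‑5,5‑dimethylcyclohex‑2‑en‑1‑one | C1C(OCC(C)C)=CC(=O)[C@@](CC=C)(CCC2(COCc3ccccc3)OCCO2)C1(C)C | intermediate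
11 | (R)‑configured acetaldehyde (CH2CHO in place of allyl of 10) | C1C(OCC(C)C)=CC(=O)[C@@](CC=O)(CCC2(COCc3ccccc3)OCCO2)C1(C)C | intermediate
12 | (S)‑6‑(2‑{2‑[(benzyloxy)methyl]‑1,3‑dioxolan‑2‑yl}ethyl)‑3‑isobutoxy‑5,5,6‑trimethylcyclohex‑2‑en‑1‑one | C1C(OCC(C)C)=CC(=O)[C@@](C)(CCC2(COCc3ccccc3)OCCO2)C1(C)C | intermediate
13 | (S)‑dienyl triflate of 12 | C1=C(OCC(C)C)C=C(OS(=O)(=O)C(F)(F)F)[C@@](C)(CCC2(COCc3ccccc3)OCCO2)C1(C)C | intermediate
14 | methyl (S)‑6‑(2‑{2‑[(benzyloxy)methyl]‑1,3‑dioxolan‑2‑yl}ethyl)‑3‑isobutoxy‑5,5,6‑trimethylcyclohexa‑1,3‑diene‑1‑carboxylate | C1=C(OCC(C)C)C=C(C(=O)OC)[C@@](C)(CCC2(COCc3ccccc3)OCCO2)C1(C)C | intermediate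
15 | methyl (S)‑6‑(2‑{2‑[(benzyloxy)methyl]‑1,3‑dioxolan‑2‑yl}ethyl)‑5,5,6‑trimethyl‑3‑oxocyclohex‑1‑ene‑1‑carboxylate | C1C(=O)C=C(C(=O)OC)[C@@](C)(CCC2(COCc3ccccc3)OCCO2)C1(C)C | intermediate
16 | methyl (2R)‑2‑{2‑[2‑(hydroxymethyl)‑1,3‑dioxolan‑2‑yl]ethyl}‑2,3,3‑trimethyl‑5‑oxocyclohexane‑1‑carboxylate (C‑1 epimers; C‑1 left undefined) | C1C(=O)CC(C(=O)OC)[C@@](C)(CCC2(CO)OCCO2)C1(C)C | intermediate
17 | methyl (2R)‑2‑[2‑(2‑formyl‑1,3‑dioxolan‑2‑yl)ethyl]‑2,3,3‑trimethyl‑5‑oxocyclohexane‑1‑carboxylate (C‑1 epimers; C‑1 left undefined) | C1C(=O)CC(C(=O)OC)[C@@](C)(CCC2(C=O)OCCO2)C1(C)C | intermediate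
18 | methyl 2‑hydroxy‑6,7,7‑trimethyl‑9‑oxospiro[bicyclo[4.3.1]decane‑3,2′‑[1,3]dioxolane]‑10‑carboxylate (hydroxyl and ester on the same face) | C1C(=O)[C@H]2[C@H](O)C3(OCCO3)CC[C@@](C)(C1(C)C)[C@@H]2C(=O)OC | intermediate
19 | caged keto lactone ketal (lactone of 18; ring‑B ketone, seven‑membered ring with ethylene ketal, cis‑fused γ‑lactone) | C1C(=O)[C@H]2[C@@H]3OC(=O)[C@H]2[C@@](C)(CCC34OCCO4)C1(C)C | intermediate
20 | trimethylsilyl enol ether of 19 | C1=C(O[Si](C)(C)C)[C@H]2[C@@H]3OC(=O)[C@H]2[C@@](C)(CCC34OCCO4)C1(C)C | intermediate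
21 | ethyl 3‑oxopentanoate | CCC(=O)CC(=O)OCC | starting material
22 | ethyl (Z)‑3‑(trifluoromethylsulfonyloxy)pent‑2‑enoate | CC/C(OS(=O)(=O)C(F)(F)F)=C/C(=O)OCC | intermediate
23 | (E)‑2‑(2‑ethoxyvinyl)‑4,4,5,5‑tetramethyl‑1,3,2‑dioxaborolane | CCO/C=C/B1OC(C)(C)C(C)(C)O1 | starting material
24 | ethyl (2Z,4E)‑5‑ethoxy‑3‑ethylpenta‑2,4‑dienoate | CCOC(=O)/C=C(CC)\C=C\OCC | intermediate
25 | 4‑ethyl‑2H‑pyran‑2‑one | CCC1=CC(=O)OC=C1 | intermediate
26 | 3,5‑dibromo‑4‑ethyl‑2H‑pyran‑2‑one | CCC1=C(Br)C(=O)OC=C1Br | intermediate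
27 | bridged lactone cycloadduct (2‑oxabicyclo[2.2.2]octenone; new centres undefined) | C15C(O[Si](C)(C)C)(C6(Br)C(=O)OC5C(Br)=C6CC)[C@H]2[C@@H]3OC(=O)[C@H]2[C@@](C)(CCC34OCCO4)C1(C)C | intermediate
28 | silyloxy cyclohexadiene after loss of CO2 (new centres undefined) | C15C(O[Si](C)(C)C)(C(Br)=C(CC)C(Br)=C5)[C@H]2[C@@H]3OC(=O)[C@H]2[C@@](C)(CCC34OCCO4)C1(C)C | intermediate
29 | ketal‑protected dihydrosalimabromide | CCc1c(Br)cc2c(c1Br)[C@H]1[C@@H]3OC(=O)[C@H]1[C@@](C)(CCC34OCCO4)C2(C)C | intermediate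
30 | dihydrosalimabromide | CCc1c(Br)cc2c(c1Br)[C@H]1[C@@H]3OC(=O)[C@H]1[C@@](C)(CCC3=O)C2(C)C | intermediate
31 | trimethylsilyl enol ether of 30 | CCc1c(Br)cc2c(c1Br)[C@H]1[C@@H]3OC(=O)[C@H]1[C@@](C)(CC=C3O[Si](C)(C)C)C2(C)C | intermediate
32 | salimabromide | CCc1c(Br)cc2c(c1Br)[C@H]1[C@@H]3OC(=O)[C@H]1[C@@](C)(C=CC3=O)C2(C)C | target

**Step count and risk**

Total step count: 23. Longest linear sequence: 18 steps (steps 2–15 and 20–23, from 3); from dimedone the sequence is 16 steps.

Steps most likely to fail: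

Step 20. The cycloaddition may stall, because the second bond has to form between the fully substituted silyloxy carbon (next to a bridgehead) and the bromine‑bearing C3 of a 4‑substituted pyrone, while the trimethylsilyl enol ether is slowly cleaved at the temperature required. The fallback sets out from ketone 19: condensation with pyrrolidine (4 Å sieves, cat. TsOH, PhMe, reflux) should give the pyrrolidine enamine F1, with the double bond toward the CH2 next to CMe2 for the same bridgehead reason. Heating F1 with pyrone 26 should lead through the bridged lactone cycloadduct F2 and, after loss of CO2, the aminocyclohexadiene F3, which eliminates pyrrolidine. The more nucleophilic enamine gives the first bond to C6 earlier, with stepwise Michael–Mannich character. The fallback comes back to the route at 29.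

Step 14. The aldol addition may start from the other enolate (CH2 next to CMe2), or the system may rest in unproductive equilibria (retro‑aldol, hemiacetal formation, base‑induced consumption of the aldehyde) before the lactone trap operates. The fallback sets out from enone ester 15: oxidative debenzylation (DDQ, CH2Cl2/H2O, visible light) should give the unsaturated alcohol F4, and Dess–Martin oxidation the unsaturated keto ester aldehyde F5. A reductive aldol cyclisation (Co(dpm)2 cat., PhSiH3, ClCH2CH2Cl) then generates the metal enolate only at the α‑carbon between the ketone and the ester‑bearing carbon by hydrometallation of the enone, and this enolate adds to the aldehyde under neutral conditions. The fallback comes back to the route at 18 (or its ester epimer), which catalytic NaOMe lactonises to 19 as in step 14.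

Step 10. Deprotonation has to occur at the hindered γ‑CH2 and sulfonylation at an enolate oxygen flanked by the quaternary carbon; incomplete enolisation, attack at carbon, or a sluggish oxidative addition in the following carbonylation may intervene. The fallback replaces enolate O‑triflation by 1,2‑addition and transposition and sets out from 12. Vinylmagnesium bromide with CeCl3 (THF, −78 °C) should give the tertiary allylic alcohol F6, and aqueous HCl should hydrolyse the enol ether and dehydrate to the 3‑vinyl enone F7. OsO4 (cat.)/NaIO4 cleaves the terminal, more electron‑rich alkene to the enone aldehyde F8, NaClO2/NaH2PO4 oxidises it to the enone acid F9, and MeI/K2CO3 esterifies. The fallback comes back to the route at 15.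

Further compounds
F1 | step 20 | pyrrolidine enamine of 19 | C1=C(N5CCCC5)[C@H]2[C@@H]3OC(=O)[C@H]2[C@@](C)(CCC34OCCO4)C1(C)C
F2 | step 20 | bridged lactone cycloadduct of F1 and 26 | C15C(N7CCCC7)(C6(Br)C(=O)OC5C(Br)=C6CC)[C@H]2[C@@H]3OC(=O)[C@H]2[C@@](C)(CCC34OCCO4)C1(C)C
F3 | step 20 | aminocyclohexadiene | C15C(N7CCCC7)(C(Br)=C(CC)C(Br)=C5)[C@H]2[C@@H]3OC(=O)[C@H]2[C@@](C)(CCC34OCCO4)C1(C)C
F4 | step 14 | methyl (S)‑6‑{2‑[2‑(hydroxymethyl)‑1,3‑dioxolan‑2‑yl]ethyl}‑5,5,6‑trimethyl‑3‑oxocyclohex‑1‑ene‑1‑carboxylate | C1C(=O)C=C(C(=O)OC)[C@@](C)(CCC2(CO)OCCO2)C1(C)C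
F5 | step 14 | methyl (S)‑6‑[2‑(2‑formyl‑1,3‑dioxolan‑2‑yl)ethyl]‑5,5,6‑trimethyl‑3‑oxocyclohex‑1‑ene‑1‑carboxylate | C1C(=O)C=C(C(=O)OC)[C@@](C)(CCC2(C=O)OCCO2)C1(C)C
F6 | step 10 | tertiary allylic alcohol from vinyl addition to 12 (carbinol centre undefined) | C1C(OCC(C)C)=CC(O)(C=C)[C@@](C)(CCC2(COCc3ccccc3)OCCO2)C1(C)C
F7 | step 10 | 3‑vinyl enone | C1C(=O)C=C(C=C)[C@@](C)(CCC2(COCc3ccccc3)OCCO2)C1(C)C
F8 | step 10 | enone aldehyde | C1C(=O)C=C(C=O)[C@@](C)(CCC2(COCc3ccccc3)OCCO2)C1(C)C
F9 | step 10 | enone acid | C1C(=O)C=C(C(=O)O)[C@@](C)(CCC2(COCc3ccccc3)OCCO2)C1(C)C
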